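**Retrosynthetic overview**
1. Target 14 ⇐ hydrogenolysis of the two benzyl ethers of acid 13 ⇐ Pinnick oxidation of tridepside aldehyde 12.
2. 12 ⇐ C–B ester bond: acyl chloride 7 + the 4-OH of diphenol 11.
3. 11 ⇐ debenzylation of 10 ⇐ O-methylation of 8 (the aroyl group doubles as the 4-O protecting group of ring A) ⇐ B–A ester bond: acyl chloride 7 + the 4-OH of aldehyde 1.
4. 7 ⇐ 5 ⇐ 3 ⇐ 1 (dibenzylation, Pinnick, oxalyl chloride); one batch of 7 serves both esterifications and all three rings are bought as 2,4-dihydroxy-6-methylbenzaldehyde 1.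
5. No ring is formed: rings A (methoxy acid), B (middle) and C (terminal orsellinoyl) are preformed arenes, linked B–A first, then C–B.

Assumption: the target has no stereocentre or stereoaxis (it is achiral), so "single enantiomer" needs no stereocontrol; 2,4-dihydroxy-6-methylbenzaldehyde (orcylaldehyde) is taken as commercially available.

**Route**

Step 1
Reactants: 1 2,4-dihydroxy-6-methylbenzaldehyde; 2 benzyl bromide
Product: 3 2,4-bis(benzyloxy)-6-methylbenzaldehyde
Conditions: BnBr (2.4 equiv), K2CO3 (3 equiv), DMF, 60 °C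
Reagents that add atoms: benzyl bromide BrCc1ccccc1
Why: Williamson ether synthesis, in which excess carbonate and warming deprotonate both phenols (including the chelated 2-OH) and the phenoxides displace bromide by SN2; no stereocentre is created.

Step 2
Reactants: 3 2,4-bis(benzyloxy)-6-methylbenzaldehyde; 4 sodium chlorite
Product: 5 2,4-bis(benzyloxy)-6-methylbenzoic acid
Conditions: NaClO2, NaH2PO4, 2-methyl-2-butene, t-BuOH/THF/H2O, 0 °C to rt
Reagents that add atoms: sodium chlorite [Na+].[O-]Cl=O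
Why: Pinnick (Lindgren) oxidation, in which chlorous acid adds to the hindered electron-rich aldehyde and fragments to the acid while 2-methyl-2-butene traps HOCl, so the benzyl ethers and the arene are untouched.

Step 3
Reactants: 5 2,4-bis(benzyloxy)-6-methylbenzoic acid; 6 oxalyl chloride
Product: 7 2,4-bis(benzyloxy)-6-methylbenzoyl chloride
Conditions: (COCl)2 (1.5 equiv), cat. DMF, dry CH2Cl2, 0 °C to rt; evaporated and used crude for both esterifications
Reagents that add atoms: oxalyl chloride ClC(=O)C(=O)Cl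
Why: Acyl chloride formation with oxalyl chloride under DMF (Vilsmeier-type) catalysis converts the hindered acid at or below room temperature with only gaseous by-products and leaves the benzyl ethers untouched.

Step 4
Reactants: 7 2,4-bis(benzyloxy)-6-methylbenzoyl chloride; 1 2,4-dihydroxy-6-methylbenzaldehyde
Product: 8 4-formyl-3-hydroxy-5-methylphenyl 2,4-bis(benzyloxy)-6-methylbenzoate
Conditions: 7 (1.05 equiv), K2CO3 (1.2 equiv), dry acetone, 0 °C to rt
Reagents that add atoms: none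
Why: Base-mediated O-acylation of a phenol by an acyl chloride (the classical depside coupling), in which carbonate ionises only the more acidic 4-OH para to the formyl group while the 2-OH stays hydrogen-bonded to and shielded by the formyl group.

Step 5
Reactants: 8 4-formyl-3-hydroxy-5-methylphenyl 2,4-bis(benzyloxy)-6-methylbenzoate; 9 methyl iodide
Product: 10 4-formyl-3-methoxy-5-methylphenyl 2,4-bis(benzyloxy)-6-methylbenzoate
Conditions: MeI (3 equiv), K2CO3 (2 equiv), dry acetone, reflux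
Reagents that add atoms: methyl iodide CI
Why: Williamson O-methylation (SN2 on MeI) of the only remaining phenol, the di-ortho-substituted aryl ester being too hindered for carbonate or phenoxide to cleave under anhydrous conditions.

Step 6
Reactants: 10 4-formyl-3-methoxy-5-methylphenyl 2,4-bis(benzyloxy)-6-methylbenzoate
Product: 11 4-formyl-3-methoxy-5-methylphenyl 2,4-dihydroxy-6-methylbenzoate
Conditions: H2 (1 atm), 10% Pd/C, EtOAc, rt, stopped after 2 equiv H2
Reagents that add atoms: none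
Why: Catalytic hydrogenolysis of the two benzylic C–O bonds is much faster than reduction of the hindered electron-rich aryl aldehyde and leaves the aryl ester and methyl ether intact.

Step 7
Reactants: 7 2,4-bis(benzyloxy)-6-methylbenzoyl chloride; 11 4-formyl-3-methoxy-5-methylphenyl 2,4-dihydroxy-6-methylbenzoate
Product: 12 4-[(4-formyl-3-methoxy-5-methylphenoxy)carbonyl]-3-hydroxy-5-methylphenyl 2,4-bis(benzyloxy)-6-methylbenzoate
Conditions: 7 (1.05 equiv), K2CO3 (1.2 equiv), dry acetone, 0 °C to rt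
Reagents that add atoms: none
Why: Second base-mediated O-acylation with the same acyl chloride, selective for the more acidic and unhindered 4-OH of 11 because the 2-OH is hydrogen-bonded to the adjacent ester carbonyl, while the anhydrous non-nucleophilic medium at low temperature keeps the existing depside link intact.

Step 8
Reactants: 12 4-[(4-formyl-3-methoxy-5-methylphenoxy)carbonyl]-3-hydroxy-5-methylphenyl 2,4-bis(benzyloxy)-6-methylbenzoate; 4 sodium chlorite
Product: 13 4-[(4-{[2,4-bis(benzyloxy)-6-methylbenzoyl]oxy}-2-hydroxy-6-methylbenzoyl)oxy]-2-methoxy-6-methylbenzoic acid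
Conditions: NaClO2, NaH2PO4, 2-methyl-2-butene (large excess), t-BuOH/THF/H2O, 0 °C to rt
Reagents that add atoms: sodium chlorite [Na+].[O-]Cl=O
Why: Buffered Pinnick oxidation with excess scavenger converts the aldehyde to the acid without hydrolysing either aryl ester and without chlorinating the ester-deactivated phenolic ring B.

Step 9
Reactants: 13 4-[(4-{[2,4-bis(benzyloxy)-6-methylbenzoyl]oxy}-2-hydroxy-6-methylbenzoyl)oxy]-2-methoxy-6-methylbenzoic acid
Product: 14 4-({4-[(2,4-dihydroxy-6-methylbenzoyl)oxy]-2-hydroxy-6-methylbenzoyl}oxy)-2-methoxy-6-methylbenzoic acid (target)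
Conditions: H2 (1 atm), 10% Pd/C, EtOAc, rt
Reagents that add atoms: none
Why: Neutral hydrogenolysis of the two remaining benzyl ethers frees ring C's phenols while the depside esters, the methyl ether and the carboxylic acid are inert, giving the achiral target.

**Compound list**
1 | 2,4-dihydroxy-6-methylbenzaldehyde | Cc1cc(O)cc(O)c1C=O | starting material
2 | benzyl bromide | BrCc1ccccc1 | starting material
3 | 2,4-bis(benzyloxy)-6-methylbenzaldehyde | Cc1cc(OCc2ccccc2)cc(OCc2ccccc2)c1C=O | intermediate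
4 | sodium chlorite | [Na+].[O-]Cl=O | starting material
5 | 2,4-bis(benzyloxy)-6-methylbenzoic acid | Cc1cc(OCc2ccccc2)cc(OCc2ccccc2)c1C(=O)O | intermediate
6 | oxalyl chloride | ClC(=O)C(=O)Cl | starting material
7 | 2,4-bis(benzyloxy)-6-methylbenzoyl chloride | Cc1cc(OCc2ccccc2)cc(OCc2ccccc2)c1C(=O)Cl | intermediate
8 | 4-formyl-3-hydroxy-5-methylphenyl 2,4-bis(benzyloxy)-6-methylbenzoate | Cc1cc(OCc2ccccc2)cc(OCc2ccccc2)c1C(=O)Oc1cc(C)c(C=O)c(O)c1 | intermediate
9 | methyl iodide | CI | starting material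
10 | 4-formyl-3-methoxy-5-methylphenyl 2,4-bis(benzyloxy)-6-methylbenzoate | Cc1cc(OCc2ccccc2)cc(OCc2ccccc2)c1C(=O)Oc1cc(C)c(C=O)c(OC)c1 | intermediate
11 | 4-formyl-3-methoxy-5-methylphenyl 2,4-dihydroxy-6-methylbenzoate | Cc1cc(O)cc(O)c1C(=O)Oc1cc(C)c(C=O)c(OC)c1 | intermediate
12 | 4-[(4-formyl-3-methoxy-5-methylphenoxy)carbonyl]-3-hydroxy-5-methylphenyl 2,4-bis(benzyloxy)-6-methylbenzoate | Cc1cc(OCc2ccccc2)cc(OCc2ccccc2)c1C(=O)Oc1cc(C)c(C(=O)Oc2cc(C)c(C=O)c(OC)c2)c(O)c1 | intermediate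
13 | 4-[(4-{[2,4-bis(benzyloxy)-6-methylbenzoyl]oxy}-2-hydroxy-6-methylbenzoyl)oxy]-2-methoxy-6-methylbenzoic acid | Cc1cc(OCc2ccccc2)cc(OCc2ccccc2)c1C(=O)Oc1cc(C)c(C(=O)Oc2cc(C)c(C(=O)O)c(OC)c2)c(O)c1 | intermediate
14 | 4-({4-[(2,4-dihydroxy-6-methylbenzoyl)oxy]-2-hydroxy-6-methylbenzoyl}oxy)-2-methoxy-6-methylbenzoic acid | COc1cc(OC(=O)c2c(C)cc(OC(=O)c3c(C)cc(O)cc3O)cc2O)cc(C)c1C(=O)O | target

**Totals**
Total step count: 9. Longest linear sequence: 9 (1 → 3 → 5 → 7 → 8 → 10 → 11 → 12 → 13 → 14; acyl chloride 7 is used twice, aldehyde 1 twice).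

**Three steps most likely to fail, with fallbacks**

Step 6 (debenzylation next to a formyl group). The risk is over-reduction of the aldehyde to the benzyl alcohol or methyl group. The fallback grows the chain in the opposite sense, so that hydrogen only ever meets a carboxylic acid. It sets out from 8. Its chelated phenol is benzylated (2, K2CO3, DMF) to 3-(benzyloxy)-4-formyl-5-methylphenyl 2,4-bis(benzyloxy)-6-methylbenzoate F1. Pinnick oxidation (4, NaH2PO4, 2-methyl-2-butene) gives 2-(benzyloxy)-4-{[2,4-bis(benzyloxy)-6-methylbenzoyl]oxy}-6-methylbenzoic acid F2. Oxalyl chloride 6 with catalytic DMF converts this into 2-(benzyloxy)-4-{[2,4-bis(benzyloxy)-6-methylbenzoyl]oxy}-6-methylbenzoyl chloride F3. F3 acylates the 4-OH of a further equivalent of 1 (K2CO3, acetone) to give 4-formyl-3-hydroxy-5-methylphenyl 2-(benzyloxy)-4-{[2,4-bis(benzyloxy)-6-methylbenzoyl]oxy}-6-methylbenzoate F4. The single free phenol is methylated (9, K2CO3, acetone) to 4-formyl-3-methoxy-5-methylphenyl 2-(benzyloxy)-4-{[2,4-bis(benzyloxy)-6-methylbenzoyl]oxy}-6-methylbenzoate F5. A second Pinnick oxidation gives 4-[(2-(benzyloxy)-4-{[2,4-bis(benzyloxy)-6-methylbenzoyl]oxy}-6-methylbenzoyl)oxy]-2-methoxy-6-methylbenzoic acid F6. One hydrogenolysis (H2, Pd/C, EtOAc) removes all three benzyl ethers and comes back to the route at 14.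

Step 7 (regioselective acylation of diphenol 11 with a hindered acyl chloride). The risk is 2-O- or bis-acylation, sluggish reaction, or base-induced scrambling of the existing depside link. The fallback reverses the roles so that the phenol partner has only one OH and the coupling runs without base. It sets out from 8 (with 10 as the source of the phenol). Pinnick oxidation of 8 gives 4-{[2,4-bis(benzyloxy)-6-methylbenzoyl]oxy}-2-hydroxy-6-methylbenzoic acid F7. Saponification of a portion of 10 (KOH, MeOH/H2O, then acid; 5 is recovered) gives 4-hydroxy-2-methoxy-6-methylbenzaldehyde F8. F7 is activated with trifluoroacetic anhydride in dry toluene as 4-{[2,4-bis(benzyloxy)-6-methylbenzoyl]oxy}-2-hydroxy-6-methylbenzoic trifluoroacetic anhydride F9 (its chelated 2-OH is tolerated; DCC is the alternative activator) and esterified with F8. This comes back to the route at 12.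

Step 8 (Pinnick oxidation of a tridepside carrying a free phenol). The risk is ring chlorination of ring B or incomplete oxidation of the hindered aldehyde. The fallback oxidises at a stage with no free phenol and carries the acid as a benzyl ester. It sets out from 10. Pinnick oxidation gives 4-{[2,4-bis(benzyloxy)-6-methylbenzoyl]oxy}-2-methoxy-6-methylbenzoic acid F10. Hydrogenolysis (H2, Pd/C; no aldehyde present) gives 4-[(2,4-dihydroxy-6-methylbenzoyl)oxy]-2-methoxy-6-methylbenzoic acid F11. Selective carboxylate alkylation (2, KHCO3, DMF, rt) gives benzyl 4-[(2,4-dihydroxy-6-methylbenzoyl)oxy]-2-methoxy-6-methylbenzoate F12. Acylation of its 4-OH with acyl chloride 7 (K2CO3, acetone) gives benzyl 4-[(4-{[2,4-bis(benzyloxy)-6-methylbenzoyl]oxy}-2-hydroxy-6-methylbenzoyl)oxy]-2-methoxy-6-methylbenzoate F13. Hydrogenolysis of the benzyl ester and both benzyl ethers comes back to the route at 14.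

**Further compounds**
F1 | step 6 | 3-(benzyloxy)-4-formyl-5-methylphenyl 2,4-bis(benzyloxy)-6-methylbenzoate | Cc1cc(OCc2ccccc2)cc(OCc2ccccc2)c1C(=O)Oc1cc(C)c(C=O)c(OCc2ccccc2)c1
F2 | step 6 | 2-(benzyloxy)-4-{[2,4-bis(benzyloxy)-6-methylbenzoyl]oxy}-6-methylbenzoic acid | Cc1cc(OCc2ccccc2)cc(OCc2ccccc2)c1C(=O)Oc1cc(C)c(C(=O)O)c(OCc2ccccc2)c1
F3 | step 6 | 2-(benzyloxy)-4-{[2,4-bis(benzyloxy)-6-methylbenzoyl]oxy}-6-methylbenzoyl chloride | Cc1cc(OCc2ccccc2)cc(OCc2ccccc2)c1C(=O)Oc1cc(C)c(C(=O)Cl)c(OCc2ccccc2)c1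
F4 | step 6 | 4-formyl-3-hydroxy-5-methylphenyl 2-(benzyloxy)-4-{[2,4-bis(benzyloxy)-6-methylbenzoyl]oxy}-6-methylbenzoate | Cc1cc(OCc2ccccc2)cc(OCc2ccccc2)c1C(=O)Oc1cc(C)c(C(=O)Oc2cc(C)c(C=O)c(O)c2)c(OCc2ccccc2)c1
F5 | step 6 | 4-formyl-3-methoxy-5-methylphenyl 2-(benzyloxy)-4-{[2,4-bis(benzyloxy)-6-methylbenzoyl]oxy}-6-methylbenzoate | Cc1cc(OCc2ccccc2)cc(OCc2ccccc2)c1C(=O)Oc1cc(C)c(C(=O)Oc2cc(C)c(C=O)c(OC)c2)c(OCc2ccccc2)c1
F6 | step 6 | 4-[(2-(benzyloxy)-4-{[2,4-bis(benzyloxy)-6-methylbenzoyl]oxy}-6-methylbenzoyl)oxy]-2-methoxy-6-methylbenzoic acid | Cc1cc(OCc2ccccc2)cc(OCc2ccccc2)c1C(=O)Oc1cc(C)c(C(=O)Oc2cc(C)c(C(=O)O)c(OC)c2)c(OCc2ccccc2)c1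
F7 | step 7 | 4-{[2,4-bis(benzyloxy)-6-methylbenzoyl]oxy}-2-hydroxy-6-methylbenzoic acid | Cc1cc(OCc2ccccc2)cc(OCc2ccccc2)c1C(=O)Oc1cc(C)c(C(=O)O)c(O)c1
F8 | step 7 | 4-hydroxy-2-methoxy-6-methylbenzaldehyde | COc1cc(O)cc(C)c1C=O
F9 | step 7 | 4-{[2,4-bis(benzyloxy)-6-methylbenzoyl]oxy}-2-hydroxy-6-methylbenzoic trifluoroacetic anhydride | Cc1cc(OCc2ccccc2)cc(OCc2ccccc2)c1C(=O)Oc1cc(C)c(C(=O)OC(=O)C(F)(F)F)c(O)c1
F10 | step 8 | 4-{[2,4-bis(benzyloxy)-6-methylbenzoyl]oxy}-2-methoxy-6-methylbenzoic acid | Cc1cc(OCc2ccccc2)cc(OCc2ccccc2)c1C(=O)Oc1cc(C)c(C(=O)O)c(OC)c1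
F11 | step 8 | 4-[(2,4-dihydroxy-6-methylbenzoyl)oxy]-2-methoxy-6-methylbenzoic acid | Cc1cc(O)cc(O)c1C(=O)Oc1cc(C)c(C(=O)O)c(OC)c1
F12 | step 8 | benzyl 4-[(2,4-dihydroxy-6-methylbenzoyl)oxy]-2-methoxy-6-methylbenzoate | Cc1cc(O)cc(O)c1C(=O)Oc1cc(C)c(C(=O)OCc2ccccc2)c(OC)c1
F13 | step 8 | benzyl 4-[(4-{[2,4-bis(benzyloxy)-6-methylbenzoyl]oxy}-2-hydroxy-6-methylbenzoyl)oxy]-2-methoxy-6-methylbenzoate | Cc1cc(OCc2ccccc2)cc(OCc2ccccc2)c1C(=O)Oc1cc(C)c(C(=O)Oc2cc(C)c(C(=O)OCc3ccccc3)c(OC)c2)c(O)c1
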